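## Retrosynthetic overview

- Target ⇐ removal of three O-methyl groups; the all-cis oxolane ⇐ hydride delivery to a 2-aryl oxocarbenium ion (hydride anti to the three cis groups), generated from the hemiketal of an aryllithium (rings B and C) and an all-cis γ-lactone (ring A).
- All-cis lactone ⇐ one flask from meso-2,3-dimethylsuccinic acid: closure to the meso anhydride, Rh-catalysed enantioselective arylative opening (fixes C3/C4), Ru-catalysed transfer hydrogenation (fixes C5), lactonisation.
- Ring B/C aryl bromide ⇐ stereoretentive aryllithium–boronate coupling of the (R)-sec-boronate made by Cu-catalysed protoboration of anethole.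
- Ring order: the anhydride ring and the γ-lactone ring are both closed in the first operation; the lactone ring is carried on as the hemiketal and becomes the oxolane in the reduction step; the three benzene rings are bought.

Assumption: for the chiral Rh and Cu catalysts (and the Ir catalyst of one fallback) the ligand antipode that gives the drawn product is used; both antipodes are available.

Ring A = aryl on C5 of the oxolane, ring B = aryl on C2, ring C = aryl of the side chain. Oxolane numbering: O1, C2 (ring B), C3, C4, C5 (ring A); the target is (2R,3S,4R,5S), all four substituents cis, with an (R) side-chain centre.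

## Route

Step 1
Reactants: 1 meso-2,3-dimethylsuccinic acid; 2 4-methoxyphenylmagnesium bromide
Product: 7 (3S,4R,5S)-5-(4-methoxyphenyl)-3,4-dimethyloxolan-2-one (all-cis), via meso-anhydride 3 (not isolated), via arylzinc chloride 4 (not isolated), via keto acid 5 (not isolated), via hydroxy acid 6 (not isolated)
Conditions: DCC, THF, rt; then 2/ZnCl2 (gives 4), [Rh(cod)Cl]2 (4 mol%), TADDOL-derived phosphoramidite (8 mol%), DMF, 50 °C; then HCO2H/Et3N (5:2), RuCl[(S,S)-TsDPEN](p-cymene) (2 mol%), 40 °C; then 2 M HCl
Reagents that add atoms: none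
Why: Proposed new method: three known reaction types are run in one flask – carbodiimide cyclodehydration of a succinic acid to its anhydride, rhodium-catalysed enantioselective desymmetrising acyl cross-coupling of the meso anhydride with an arylzinc (oxidative addition into one enantiotopic acyl C–O bond fixes the absolute sense of the two untouched methyl-bearing centres as 2S,3R in 5), and Noyori-type asymmetric transfer hydrogenation in which the (S,S)-catalyst overrides the Felkin–Anh bias to give the (4S)-alcohol 6 that lactonises on acidification – and they should be compatible because the urea is inert, formic acid quenches surplus arylzinc before the ruthenium catalyst is added, and transfer hydrogenation tolerates DMF and zinc salts.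

Step 2
Reactants: 8 (E)-anethole; 9 bis(pinacolato)diboron
Product: 10 2-[(2R)-1-(4-methoxyphenyl)propan-2-yl]-4,4,5,5-tetramethyl-1,3,2-dioxaborolane
Conditions: CuCl (5 mol%), chiral imidazolinium NHC precursor (5.5 mol%), NaOt-Bu (20 mol%), MeOH (2 equiv), THF, −50 °C
Reagents that add atoms: none
Why: Copper-catalysed enantioselective protoboration (borylcupration then protonation): Cu–Bpin adds syn with boron at the carbon remote from the arene and copper at the benzylic carbon, methanol protonates C–Cu, and the chiral NHC ligand selects the alkene face to give the (R)-boronate.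

Step 3
Reactants: 10 the (R)-boronate; 11 4-bromo-2-iodo-1-methoxybenzene
Product: 14 4-bromo-1-methoxy-2-[(2R)-1-(4-methoxyphenyl)propan-2-yl]benzene, via aryllithium 12 (not isolated), via boronate complex 13 (not isolated)
Conditions: 11, t-BuLi (2.0 equiv), THF, −78 °C; 10, −78 → 0 °C; solvent switch to MeOH; NBS (1.1 equiv), −78 °C → rt
Reagents that add atoms: none
Why: Stereospecific aryllithium–boronic ester coupling (1,2-metalate rearrangement of a boronate complex): iodine–lithium exchange is selective over bromine, NBS attacks the electron-rich ring of 13 para to boron, the secondary alkyl group migrates from boron to the ipso carbon with retention, and loss of bromide and the boryl group restores the arene, so the (R) centre of 10 is carried unchanged into 14.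

Step 4
Reactants: 14 the aryl bromide; 7 the all-cis lactone
Product: 16 (3S,4R,5S)-2-{4-methoxy-3-[(2R)-1-(4-methoxyphenyl)propan-2-yl]phenyl}-5-(4-methoxyphenyl)-3,4-dimethyloxolan-2-ol (anomer mixture, used crude), via aryllithium 15 (not isolated)
Conditions: 14, t-BuLi (2.1 equiv), THF, −78 °C; 7, −78 °C, 1 h; AcOH, −78 °C
Reagents that add atoms: none
Why: Bromine–lithium exchange and 1,2-addition of the aryllithium to the lactone carbonyl stop at the lithium hemiketal alkoxide at −78 °C (no second addition), the cold acetic acid quench avoids epimerisation next to the masked ketone, and no new stereocentre needs control because C2 is set in the next step.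

Step 5
Reactants: 16 the hemiketal
Product: 18 (2R,3S,4R,5S)-2-{4-methoxy-3-[(2R)-1-(4-methoxyphenyl)propan-2-yl]phenyl}-5-(4-methoxyphenyl)-3,4-dimethyloxolane, via oxocarbenium ion 17 (not isolated)
Conditions: Et3SiH (4 equiv), BF3·OEt2 (2 equiv), CH2Cl2, −78 → −40 °C; sat. NaHCO3
Reagents that add atoms: none
Why: Lewis acid-promoted reductive deoxygenation of a cyclic hemiketal (ionic hydrogenation): BF3 ionises 16 to the 2-aryl oxocarbenium ion 17 and triethylsilane delivers hydride to the face opposite the three cis substituents at C3, C4 and C5, which puts ring B cis to them and gives the all-cis (2R) oxolane under kinetic control at low temperature.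

Step 6
Reactants: 18 the tris(methyl ether)
Product: 19 4-[(2S,3R,4S,5R)-5-{4-hydroxy-3-[(2R)-1-(4-hydroxyphenyl)propan-2-yl]phenyl}-3,4-dimethyloxolan-2-yl]phenol (target; the same compound as (2R,3S,4R,5S) in the numbering used above)
Conditions: LiPPh2 (0.5 M in THF, 8 equiv), THF, 25 → 50 °C; AcOH, 0 °C
Reagents that add atoms: none
Why: Nucleophilic demethylation of aryl methyl ethers by lithium diphenylphosphide (SN2 at the methyl carbon) is basic and non-acidic, so the acid-labile all-cis bis-benzylic oxolane and all five stereocentres are untouched while the three phenols are released.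

## Compound list

1 | meso-2,3-dimethylsuccinic acid, (2R,3S)-2,3-dimethylbutanedioic acid | C[C@@H](C(=O)O)[C@H](C)C(=O)O | starting material
2 | 4-methoxyphenylmagnesium bromide (1.0 M in THF) | COc1ccc([Mg]Br)cc1 | starting material
3 | meso-2,3-dimethylsuccinic anhydride, (3R,4S)-3,4-dimethyloxolane-2,5-dione | C[C@@H]1[C@H](C)C(=O)OC1=O | intermediate
4 | (4-methoxyphenyl)zinc chloride | COc1ccc([Zn]Cl)cc1 | intermediate
5 | (2S,3R)-4-(4-methoxyphenyl)-2,3-dimethyl-4-oxobutanoic acid | C[C@@H](C(=O)c1ccc(OC)cc1)[C@H](C)C(=O)O | intermediate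
6 | (2S,3R,4S)-4-hydroxy-4-(4-methoxyphenyl)-2,3-dimethylbutanoic acid | C[C@@H]([C@H](O)c1ccc(OC)cc1)[C@H](C)C(=O)O | intermediate
7 | (3S,4R,5S)-5-(4-methoxyphenyl)-3,4-dimethyloxolan-2-one | C[C@@H]1[C@H](C)C(=O)O[C@@H]1c1ccc(OC)cc1 | intermediate
8 | (E)-anethole, 1-methoxy-4-[(1E)-prop-1-en-1-yl]benzene | C/C=C/c1ccc(OC)cc1 | starting material
9 | bis(pinacolato)diboron | CC1(C)OB(OC1(C)C)B1OC(C)(C)C(C)(C)O1 | starting material
10 | 2-[(2R)-1-(4-methoxyphenyl)propan-2-yl]-4,4,5,5-tetramethyl-1,3,2-dioxaborolane | CC1(C)OB(OC1(C)C)[C@H](C)Cc1ccc(OC)cc1 | intermediate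
11 | 4-bromo-2-iodo-1-methoxybenzene | COc1ccc(Br)cc1I | starting material
12 | (5-bromo-2-methoxyphenyl)lithium | [Li]c1cc(Br)ccc1OC | intermediate
13 | lithium (5-bromo-2-methoxyphenyl)[(2R)-1-(4-methoxyphenyl)propan-2-yl](pinacolato)borate | [Li+].COc1ccc(Br)cc1[B-]1(OC(C)(C)C(C)(C)O1)[C@H](C)Cc1ccc(OC)cc1 | intermediate
14 | 4-bromo-1-methoxy-2-[(2R)-1-(4-methoxyphenyl)propan-2-yl]benzene | COc1ccc(Br)cc1[C@H](C)Cc1ccc(OC)cc1 | intermediate
15 | {4-methoxy-3-[(2R)-1-(4-methoxyphenyl)propan-2-yl]phenyl}lithium | [Li]c1ccc(OC)c(c1)[C@H](C)Cc1ccc(OC)cc1 | intermediate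
16 | (3S,4R,5S)-2-{4-methoxy-3-[(2R)-1-(4-methoxyphenyl)propan-2-yl]phenyl}-5-(4-methoxyphenyl)-3,4-dimethyloxolan-2-ol, anomer mixture | C[C@@H]1[C@H](C)C(O)(c2ccc(OC)c([C@H](C)Cc3ccc(OC)cc3)c2)O[C@@H]1c1ccc(OC)cc1 | intermediate
17 | (3S,4R,5S)-2-{4-methoxy-3-[(2R)-1-(4-methoxyphenyl)propan-2-yl]phenyl}-5-(4-methoxyphenyl)-3,4-dimethyl-4,5-dihydro-3H-furan-1-ium (oxocarbenium ion) | C[C@@H]1[C@H](C)C(c2ccc(OC)c([C@H](C)Cc3ccc(OC)cc3)c2)=[O+][C@@H]1c1ccc(OC)cc1 | intermediate
18 | (2R,3S,4R,5S)-2-{4-methoxy-3-[(2R)-1-(4-methoxyphenyl)propan-2-yl]phenyl}-5-(4-methoxyphenyl)-3,4-dimethyloxolane | C[C@@H]1[C@H](C)[C@H](c2ccc(OC)c([C@H](C)Cc3ccc(OC)cc3)c2)O[C@@H]1c1ccc(OC)cc1 | intermediate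
19 | 4-[(2S,3R,4S,5R)-5-{4-hydroxy-3-[(2R)-1-(4-hydroxyphenyl)propan-2-yl]phenyl}-3,4-dimethyloxolan-2-yl]phenol | C[C@@H]1[C@H](C)[C@H](c2ccc(O)c([C@H](C)Cc3ccc(O)cc3)c2)O[C@@H]1c1ccc(O)cc1 | target

## Step count and risks

Total: 6 steps. Longest linear sequence: 5 steps (8 → 10 → 14 → 16 → 18 → 19); the lactone branch (1 → 7) is one step and joins at step 4.

Steps most likely to fail:

Step 1. The telescoping is untested: the phosphoramidite or rhodium residues may slow the ruthenium catalyst, and the reduction is mismatched (it must go against the Felkin–Anh preference of an α-branched aryl ketone). The enantiomeric excess of the arylation is expected to be only about 85–90%; the minor enantiomer of 5 ends up as the 4,5-trans lactone, a diastereomer that must be separated from 7. Fallback, setting out from 1 and coming back at 7: the diacid is closed with acetyl chloride to the isolated meso-anhydride 3, the same rhodium-catalysed arylation with 4 gives keto acid 5, which is isolated; its carboxylate is then reduced under substrate (Felkin–Anh) control with LiBH(s-Bu)3 at −78 °C to (2S,3R,4R)-4-hydroxy-4-(4-methoxyphenyl)-2,3-dimethylbutanoic acid F1, kept as its triethylammonium salt so that it does not lactonise, and an intramolecular Mitsunobu lactonisation (PPh3, DIAD, THF, 0 °C) closes the ring with inversion at C4 to give 7. Here C5 is set by substrate control plus SN2 inversion instead of by the catalyst.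

Step 3. The ring of complex 13 carries its methoxy group ortho to boron and a bromine, so attack of NBS at the C–B carbon (giving the alkyl bromide) may compete with attack on the ring. Fallback, setting out from 11 and coming back at 14: commercial 1-methoxy-4-(prop-1-yn-1-yl)benzene is protoborated with 9 (CuCl, xantphos, NaOt-Bu, MeOH) by syn addition to 2-[(1Z)-1-(4-methoxyphenyl)prop-1-en-2-yl]-4,4,5,5-tetramethyl-1,3,2-dioxaborolane F2; Suzuki coupling with 11 at the C–I bond only (Pd(PPh3)4, K2CO3, dioxane/water, 60 °C) gives 4-bromo-1-methoxy-2-[(1E)-1-(4-methoxyphenyl)prop-1-en-2-yl]benzene F3; asymmetric hydrogenation of this trisubstituted alkene (H2, 50 bar, [Ir(cod)(t-Bu-PHOX)]BArF, CH2Cl2) sets the (R) centre and gives 14 with the aryl bromide intact.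

Step 5. The all-cis product is the least stable diastereomer and its benzylic C–O bonds can re-ionise under BF3, so epimerisation at C2 or C5 or over-reduction is possible if the mixture warms. Fallback, setting out from 16 and coming back at 18: 16 is dehydrated (MsCl, Et3N, CH2Cl2, 0 °C) to the cyclic enol ether (2S,3R)-5-{4-methoxy-3-[(2R)-1-(4-methoxyphenyl)propan-2-yl]phenyl}-2-(4-methoxyphenyl)-3,4-dimethyl-2,3-dihydrofuran F4, and heterogeneous hydrogenation (H2, Rh/Al2O3, EtOAc, rt) adds both hydrogens from the face opposite ring A and the C4 methyl group, giving 18 without any cationic intermediate.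

## Further compounds

F1 | step 1 | (2S,3R,4R)-4-hydroxy-4-(4-methoxyphenyl)-2,3-dimethylbutanoic acid | C[C@@H]([C@@H](O)c1ccc(OC)cc1)[C@H](C)C(=O)O
F2 | step 3 | 2-[(1Z)-1-(4-methoxyphenyl)prop-1-en-2-yl]-4,4,5,5-tetramethyl-1,3,2-dioxaborolane | COc1ccc(/C=C(\C)B2OC(C)(C)C(C)(C)O2)cc1
F3 | step 3 | 4-bromo-1-methoxy-2-[(1E)-1-(4-methoxyphenyl)prop-1-en-2-yl]benzene | COc1ccc(Br)cc1/C(C)=C/c1ccc(OC)cc1
F4 | step 5 | (2S,3R)-5-{4-methoxy-3-[(2R)-1-(4-methoxyphenyl)propan-2-yl]phenyl}-2-(4-methoxyphenyl)-3,4-dimethyl-2,3-dihydrofuran | C[C@@H]1C(C)=C(c2ccc(OC)c([C@H](C)Cc3ccc(OC)cc3)c2)O[C@@H]1c1ccc(OC)cc1
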